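**Plan**

Target numbering: C1 is the quaternary carbinol carrying C7 (CH2OBz); C2 bears OH, C3 OBz, C4=C5 is the alkene, C6 bears OBz.
Retrosynthesis first removes the three benzoates and the O1/O2/O3 protection and raises C7 to CO2H. C1 then carries an oxygen and a carboxyl carbon and is flanked by oxygenated C6 with C4=C5 beyond it, which is the α-alkoxy γ,δ-unsaturated acid pattern of an ester enolate Claisen rearrangement.
Cutting C1–C6 (re-forming C4–O and C5=C6) gives a δ-lactone C7(=O)–C1–C2–C3–C4–O with an E enol ether arm on C4. Cutting C5=C6 (Wittig) and the lactone C7–O bond leads back to a 3,4-O-isopropylidene-D-galacturonic acid lactol.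
Forward: the uronic acid chain is extended at its C1, the lactone ring is closed, the Ireland–Claisen shift turns the lactone into the only carbocycle, and the benzoates are then added one at a time.
Stereochemistry: C2 and C3 are C4 and C3 of D-galactose. C1 and C6 arise in the rearrangement: C1 is relayed from the lactone carbinol centre C4 (galactose C2) through the ring-enforced boat, and C6 follows from the E enol ether geometry.

Key step: step 7

Remark: from the Wittig product onward atoms carry the target numbers (C7 = galacturonic C6, C1 = C5, C2 = C4, C3 = C3, C4 = C2, C5 = C1, C6 = the ylide carbon). The phosphonium chloride of step 4 is taken as purchasable (otherwise one step from PPh3 and 4-methoxybenzyl chloromethyl ether).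

**Step 1**
Reactants: 1 phenyl 1-thio-β-D-galactopyranoside
Product: 3 phenyl 3,4-O-isopropylidene-1-thio-β-D-galactopyranoside, via 6-O-methoxyisopropyl mixed acetal 2 (not isolated)
Conditions: Me2C(OMe)2, CSA (cat.), acetone, rt; Et3N; then MeOH–H2O 10:1, 60 °C
Reagents that add atoms: 2,2-dimethoxypropane, COC(C)(C)OC
Why: acid-catalysed transacetalisation under thermodynamic control takes the only cis-vicinal diol of the pyranoside (O3/O4) into a dioxolane, while O6 is caught only as a labile mixed acetal that the aqueous methanol stage hydrolyses; no stereocentre is touched.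

**Step 2**
Reactants: 3 phenyl 3,4-O-isopropylidene-1-thio-β-D-galactopyranoside
Product: 5 phenyl 3,4-O-isopropylidene-1-thio-β-D-galactopyranosiduronic acid, via C6 aldehyde 4 (not isolated)
Conditions: TEMPO (0.2 equiv), PhI(OAc)2 (2.5 equiv), CH2Cl2–H2O 2:1, rt
Reagents that add atoms: water, O
Why: TEMPO/PhI(OAc)2 (oxoammonium) oxidation is selective for the primary alcohol and carries the aldehyde hydrate on to the acid, leaving the secondary 2-OH and the thioglycoside sulfur untouched, as is established for thioglycoside uronic acids.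

**Step 3**
Reactants: 5 phenyl 3,4-O-isopropylidene-1-thio-β-D-galactopyranosiduronic acid
Product: 6 3,4-O-isopropylidene-D-galactopyranuronic acid (lactol, both anomers)
Conditions: NBS (1.3 equiv), acetone–H2O 9:1, −15 → 0 °C
Reagents that add atoms: water, O
Why: thioglycoside hydrolysis by bromonium activation of sulfur and capture of the oxocarbenium ion by water should spare the acetonide in the cold, acetone-rich medium; the anomeric configuration is irrelevant because C1 becomes an alkene carbon.

**Step 4**
Reactants: 6 3,4-O-isopropylidene-D-galactopyranuronic acid; 7 (4-methoxybenzyloxymethyl)triphenylphosphonium chloride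
Product: 8 (E)-6-deoxy-3,4-O-isopropylidene-7-O-(4-methoxybenzyl)-L-galacto-hept-6-enonic acid
Conditions: 7 (5 equiv), KN(SiMe3)2 (4.8 equiv), THF, 0 °C; then 6 in THF–DMSO, 0 °C → rt; NaH2PO4 (pH 5) work-up at 0 °C
Reagents that add atoms: (4-methoxybenzyloxymethyl)triphenylphosphonium chloride (7), [Cl-].COc1ccc(COC[P+](c2ccccc2)(c2ccccc2)c2ccccc2)cc1
Why: Wittig olefination of the open-chain aldehyde form of the lactol, run on the carboxylate so that the uronic α-carbon cannot be deprotonated and lose the acetonide oxygen by β-elimination; alkoxymethylene ylides give both alkene geometries, so 8 is expected together with its Z isomer, which is removed after step 5.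

**Step 5**
Reactants: 8 (E)-6-deoxy-3,4-O-isopropylidene-7-O-(4-methoxybenzyl)-L-galacto-hept-6-enonic acid
Product: 9 (E)-6-deoxy-3,4-O-isopropylidene-7-O-(4-methoxybenzyl)-L-galacto-hept-6-enono-1,5-lactone
Conditions: DCC (1.2 equiv), DMAP (0.1 equiv), CH2Cl2 (0.01 M), 0 °C → rt; chromatography on Et3N-deactivated SiO2
Reagents that add atoms: none
Why: Steglich-type carbodiimide activation lets the allylic C4 hydroxyl, the only one that can reach C7 through a six-membered ring, close the δ-lactone (the α-hydroxyl cannot cyclise); the E and Z lactones should be separable at this neutral stage and only the E isomer is taken on.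

**Step 6**
Reactants: 9 (E)-6-deoxy-3,4-O-isopropylidene-7-O-(4-methoxybenzyl)-L-galacto-hept-6-enono-1,5-lactone
Product: 10 (E)-6-deoxy-3,4-O-isopropylidene-2-O-(methoxymethyl)-7-O-(4-methoxybenzyl)-L-galacto-hept-6-enono-1,5-lactone
Conditions: MeOCH2Cl (3 equiv), iPr2NEt (5 equiv), Bu4NI (cat.), CH2Cl2, 0 °C → rt
Reagents that add atoms: chloromethyl methyl ether, COCCl
Why: MOM ether formation (O-alkylation by the oxocarbenium-like chloromethyl ether) under a hindered amine that neither enolises the lactone nor harms the enol ether; the C1 configuration is kept, although the next step erases it.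

**Step 7**
Reactants: 10 (E)-6-deoxy-3,4-O-isopropylidene-2-O-(methoxymethyl)-7-O-(4-methoxybenzyl)-L-galacto-hept-6-enono-1,5-lactone
Product: 13 (1S,2R,3R,6R)-2,3-(isopropylidenedioxy)-6-(4-methoxybenzyloxy)-1-(methoxymethoxy)cyclohex-4-ene-1-carboxylic acid, via trimethylsilyl ketene acetal 11 (not isolated), via trimethylsilyl ester 12 (not isolated)
Conditions: Me3SiCl–Et3N (1:1, 4 equiv), THF, −78 °C, then KN(SiMe3)2 (1.5 equiv) added slowly; −78 °C → rt, then PhMe, 80 °C if needed; aq. NaH2PO4 work-up
Reagents that add atoms: none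
Why: Deprotonation at C1 in the presence of Me3SiCl gives the endocyclic O-silyl ketene acetal (C1=C7), which undergoes a concerted suprafacial [3,3] shift in which C1 bonds to C6 while C4–O breaks and C4=C5 forms, and aqueous work-up cleaves the silyl ester to the acid. The closest known chemistry is the Ireland–Claisen ring contraction of alkenyl-lactone silyl ketene acetals to cycloalkenecarboxylic acids, with the dioxanone-to-dihydropyran Claisen rearrangement as its α-alkoxy counterpart. The six-membered carbocycle closes by pericyclic C1–C6 bond formation across the lactone in a bicyclo[2.2.2]octene-like array, which allows only a boat transition state; the cis-fused acetonide, which eclipses C2–C3, predisposes the lactone to that boat. C1 is set by the C4 stereocentre (galactose C2): the enol ether arm reaches only the ketene acetal face on which it stands, the face syn to the acetonide, so C7 ends anti to the C2/C3 oxygens and O1 syn to them. C6 is set by the E enol ether geometry within the enforced boat, which places O6 cis to C7, and the alkoxy donor on C6 should also speed the shift. The selectivity needed is O-silylation ahead of β-elimination of the C2 acetonide oxygen from the potassium enolate, which the silyl chloride present during deprotonation secures.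

**Step 8**
Reactants: 13 (1S,2R,3R,6R)-2,3-(isopropylidenedioxy)-6-(4-methoxybenzyloxy)-1-(methoxymethoxy)cyclohex-4-ene-1-carboxylic acid
Product: 14 [(1S,2R,3R,6R)-2,3-(isopropylidenedioxy)-6-(4-methoxybenzyloxy)-1-(methoxymethoxy)cyclohex-4-en-1-yl]methanol
Conditions: LiAlH4 (3 equiv), THF, 0 °C → reflux; H2O/NaOH work-up
Reagents that add atoms: none
Why: LiAlH4 reduction of the carboxylate reaches the neopentyl-type primary alcohol, and acetonide, MOM ether, PMB ether and the isolated alkene are inert to hydride; no stereocentre is affected.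

**Step 9**
Reactants: 14 [(1S,2R,3R,6R)-2,3-(isopropylidenedioxy)-6-(4-methoxybenzyloxy)-1-(methoxymethoxy)cyclohex-4-en-1-yl]methanol; 15 benzoyl chloride
Product: 16 [(1S,2R,3R,6R)-2,3-(isopropylidenedioxy)-6-(4-methoxybenzyloxy)-1-(methoxymethoxy)cyclohex-4-en-1-yl]methyl benzoate
Conditions: BzCl (1.5 equiv), pyridine, DMAP (0.1 equiv), CH2Cl2, 0 °C → rt
Reagents that add atoms: benzoyl chloride (15), O=C(Cl)c1ccccc1
Why: DMAP-catalysed acylation of the only free hydroxyl, the primary C7 alcohol.

**Step 10**
Reactants: 16 [(1S,2R,3R,6R)-2,3-(isopropylidenedioxy)-6-(4-methoxybenzyloxy)-1-(methoxymethoxy)cyclohex-4-en-1-yl]methyl benzoate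
Product: 17 [(1S,2R,3R,6R)-6-hydroxy-2,3-(isopropylidenedioxy)-1-(methoxymethoxy)cyclohex-4-en-1-yl]methyl benzoate
Conditions: DDQ (1.5 equiv), CH2Cl2–pH 7 phosphate buffer 10:1, 0 °C → rt
Reagents that add atoms: none
Why: oxidative PMB ether cleavage (benzylic hydride abstraction by DDQ, then hydrolysis of the oxocarbenium ion) frees O6 without touching the C6–O bond, and benzoate, MOM ether and acetonide are stable in the buffered medium.

**Step 11**
Reactants: 17 [(1S,2R,3R,6R)-6-hydroxy-2,3-(isopropylidenedioxy)-1-(methoxymethoxy)cyclohex-4-en-1-yl]methyl benzoate; 15 benzoyl chloride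
Product: 18 [(1S,2R,3R,6R)-6-(benzoyloxy)-2,3-(isopropylidenedioxy)-1-(methoxymethoxy)cyclohex-4-en-1-yl]methyl benzoate
Conditions: BzCl (3 equiv), pyridine, DMAP (0.5 equiv), CH2Cl2, rt → 40 °C
Reagents that add atoms: benzoyl chloride (15), O=C(Cl)c1ccccc1
Why: DMAP-catalysed acylation of the sole free hydroxyl; the allylic C6 alcohol next to the quaternary C1 is hindered but has no competitor, and acylation at oxygen keeps the C6 configuration.

**Step 12**
Reactants: 18 [(1S,2R,3R,6R)-6-(benzoyloxy)-2,3-(isopropylidenedioxy)-1-(methoxymethoxy)cyclohex-4-en-1-yl]methyl benzoate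
Product: 20 [(1R,2R,3R,6R)-6-(benzoyloxy)-1,2,3-trihydroxycyclohex-4-en-1-yl]methyl benzoate, via 1-O-methoxymethyl 2,3-diol 19 (not isolated)
Conditions: CF3CO2H–H2O 9:1, 0 °C → rt
Reagents that add atoms: none
Why: acid-catalysed acetal hydrolysis removes the acetonide and then the tertiary MOM ether, while both benzoates are stable to aqueous acid and their migration to the tertiary O1 or the hindered O2 is thermodynamically uphill.

**Step 13**
Reactants: 20 [(1R,2R,3R,6R)-6-(benzoyloxy)-1,2,3-trihydroxycyclohex-4-en-1-yl]methyl benzoate; 15 benzoyl chloride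
Product: 21 [(1R,2R,3R,6R)-3,6-bis(benzoyloxy)-1,2-dihydroxycyclohex-4-en-1-yl]methyl benzoate (CNP0128482.3)
Conditions: BzCl (1.1 equiv), pyridine–CH2Cl2 1:4, −40 → −20 °C
Reagents that add atoms: benzoyl chloride (15), O=C(Cl)c1ccccc1
Why: kinetically controlled monoacylation, in which the allylic O3 is the only unhindered hydroxyl (O1 is tertiary, O2 is flanked by the quaternary C1), so one equivalent of acid chloride at low temperature should acylate O3 selectively.

**Compound list** (ring locants in names 13–21 follow the target numbering defined in the plan)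

1 | phenyl 1-thio-β-D-galactopyranoside | OC[C@H]1O[C@@H](Sc2ccccc2)[C@H](O)[C@@H](O)[C@H]1O | starting material
2 | phenyl 3,4-O-isopropylidene-6-O-(2-methoxypropan-2-yl)-1-thio-β-D-galactopyranoside (formed in the flask) | COC(C)(C)OC[C@H]1O[C@@H](Sc2ccccc2)[C@H](O)[C@H]2OC(C)(C)O[C@@H]12 | intermediate
3 | phenyl 3,4-O-isopropylidene-1-thio-β-D-galactopyranoside | OC[C@H]1O[C@@H](Sc2ccccc2)[C@H](O)[C@H]2OC(C)(C)O[C@@H]12 | intermediate
4 | phenyl 3,4-O-isopropylidene-1-thio-β-D-galacto-hexodialdo-1,5-pyranoside (formed in the flask) | O=C[C@H]1O[C@@H](Sc2ccccc2)[C@H](O)[C@H]2OC(C)(C)O[C@@H]12 | intermediate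
5 | phenyl 3,4-O-isopropylidene-1-thio-β-D-galactopyranosiduronic acid | OC(=O)[C@H]1O[C@@H](Sc2ccccc2)[C@H](O)[C@H]2OC(C)(C)O[C@@H]12 | intermediate
6 | 3,4-O-isopropylidene-D-galactopyranuronic acid (lactol, both anomers) | OC(=O)[C@H]1OC(O)[C@H](O)[C@H]2OC(C)(C)O[C@@H]12 | intermediate
7 | (4-methoxybenzyloxymethyl)triphenylphosphonium chloride | [Cl-].COc1ccc(COC[P+](c2ccccc2)(c2ccccc2)c2ccccc2)cc1 | starting material
8 | (E)-6-deoxy-3,4-O-isopropylidene-7-O-(4-methoxybenzyl)-L-galacto-hept-6-enonic acid | OC(=O)[C@@H](O)[C@@H]1OC(C)(C)O[C@@H]1[C@@H](O)/C=C/OCc1ccc(OC)cc1 | intermediate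
9 | (E)-6-deoxy-3,4-O-isopropylidene-7-O-(4-methoxybenzyl)-L-galacto-hept-6-enono-1,5-lactone; (3S,4S,5R,6S)-3-hydroxy-4,5-(isopropylidenedioxy)-6-[(E)-2-(4-methoxybenzyloxy)ethenyl]oxan-2-one | O=C1[C@@H](O)[C@@H]2OC(C)(C)O[C@@H]2[C@H](/C=C/OCc2ccc(OC)cc2)O1 | intermediate
10 | 2-O-methoxymethyl ether of 9; (3S,4R,5R,6S)-4,5-(isopropylidenedioxy)-3-(methoxymethoxy)-6-[(E)-2-(4-methoxybenzyloxy)ethenyl]oxan-2-one | O=C1[C@@H](OCOC)[C@@H]2OC(C)(C)O[C@@H]2[C@H](/C=C/OCc2ccc(OC)cc2)O1 | intermediate
11 | trimethylsilyl ketene acetal of 10, C1=C7 endocyclic (formed in the flask) | C[Si](C)(C)OC1=C(OCOC)[C@@H]2OC(C)(C)O[C@@H]2[C@H](/C=C/OCc2ccc(OC)cc2)O1 | intermediate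
12 | trimethylsilyl ester of 13 (formed in the flask) | C[Si](C)(C)OC(=O)[C@@]1(OCOC)[C@@H]2OC(C)(C)O[C@@H]2C=C[C@H]1OCc1ccc(OC)cc1 | intermediate
13 | (1S,2R,3R,6R)-2,3-(isopropylidenedioxy)-6-(4-methoxybenzyloxy)-1-(methoxymethoxy)cyclohex-4-ene-1-carboxylic acid | OC(=O)[C@@]1(OCOC)[C@@H]2OC(C)(C)O[C@@H]2C=C[C@H]1OCc1ccc(OC)cc1 | intermediate
14 | [(1S,2R,3R,6R)-2,3-(isopropylidenedioxy)-6-(4-methoxybenzyloxy)-1-(methoxymethoxy)cyclohex-4-en-1-yl]methanol | OC[C@@]1(OCOC)[C@@H]2OC(C)(C)O[C@@H]2C=C[C@H]1OCc1ccc(OC)cc1 | intermediate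
15 | benzoyl chloride | O=C(Cl)c1ccccc1 | starting material
16 | [(1S,2R,3R,6R)-2,3-(isopropylidenedioxy)-6-(4-methoxybenzyloxy)-1-(methoxymethoxy)cyclohex-4-en-1-yl]methyl benzoate | O=C(OC[C@@]1(OCOC)[C@@H]2OC(C)(C)O[C@@H]2C=C[C@H]1OCc1ccc(OC)cc1)c1ccccc1 | intermediate
17 | [(1S,2R,3R,6R)-6-hydroxy-2,3-(isopropylidenedioxy)-1-(methoxymethoxy)cyclohex-4-en-1-yl]methyl benzoate | O=C(OC[C@@]1(OCOC)[C@@H]2OC(C)(C)O[C@@H]2C=C[C@H]1O)c1ccccc1 | intermediate
18 | [(1S,2R,3R,6R)-6-(benzoyloxy)-2,3-(isopropylidenedioxy)-1-(methoxymethoxy)cyclohex-4-en-1-yl]methyl benzoate | O=C(OC[C@@]1(OCOC)[C@@H]2OC(C)(C)O[C@@H]2C=C[C@H]1OC(=O)c1ccccc1)c1ccccc1 | intermediate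
19 | [(1R,2R,3R,6R)-6-(benzoyloxy)-2,3-dihydroxy-1-(methoxymethoxy)cyclohex-4-en-1-yl]methyl benzoate (formed in the flask) | O=C(OC[C@@]1(OCOC)[C@H](O)[C@H](O)C=C[C@H]1OC(=O)c1ccccc1)c1ccccc1 | intermediate
20 | [(1R,2R,3R,6R)-6-(benzoyloxy)-1,2,3-trihydroxycyclohex-4-en-1-yl]methyl benzoate | O=C(OC[C@@]1(O)[C@H](O)[C@H](O)C=C[C@H]1OC(=O)c1ccccc1)c1ccccc1 | intermediate
21 | [(1R,2R,3R,6R)-3,6-bis(benzoyloxy)-1,2-dihydroxycyclohex-4-en-1-yl]methyl benzoate (CNP0128482.3) | O=C(OC[C@@]1(O)[C@H](O)[C@H](OC(=O)c2ccccc2)C=C[C@H]1OC(=O)c1ccccc1)c1ccccc1 | target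

Total step count: 13. Longest linear sequence: 13 steps (from 1).

**Steps most likely to fail**

Step 7. The potassium enolate may expel the C2 acetonide oxygen (β-elimination) before it is silylated, or the labile trimethylsilyl ketene acetal may be lost before a slow boat rearrangement. Fallback, setting out from 10 and returning at 13: the enolate is avoided altogether by soft enolisation with tBuMe2SiOSO2CF3 and Et3N in benzene at 0 °C → rt, as practised for lactone Claisen rearrangements of morpholinones and dioxanones. This gives the isolable tert-butyldimethylsilyl ketene acetal F1. Heating F1 in toluene (90–110 °C) as a separate thermal step should give the tert-butyldimethylsilyl ester F2, which K2CO3 in aqueous MeOH cleaves to 13.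

Step 4. The olefination is expected to deliver both enol ether geometries, which costs material and makes the route depend on a chromatographic separation; the polyanionic lactol may also react sluggishly. Fallback, setting out from 6 and 7 and returning at 8: the phosphonium salt 7 is hydrolysed with aqueous NaOH (loss of benzene) to [(4-methoxybenzyloxy)methyl]diphenylphosphine oxide F3. Its lithio derivative (LiN(iPr)2, THF, −78 °C, excess) adds to lactol 6 in a Horner–Wittig reaction that stops at the β-hydroxy phosphine oxides. The threo β-hydroxy phosphine oxide adduct F4 is separated by crystallisation or chromatography and treated with KH in DMF, where stereospecific syn-elimination of diphenylphosphinate should give 8 as the E isomer only.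

Step 13. Acylation may spill over to O2 or go twice, or the base may trigger benzoyl migration. Fallback, setting out from 20 and returning at 21: trimethyl orthobenzoate and CSA (cat.) in MeCN convert the cis-2,3-diol into the cyclic 2,3-orthobenzoate F5. Mild aqueous AcOH then opens it, which delivers exactly one benzoyl group to the O2/O3 pair. The ester is expected on the pseudo-axial oxygen, which should be O3 in the half-chair that keeps C7 equatorial, giving 21.

**Further compounds**

F1 | step 7 | tert-butyldimethylsilyl ketene acetal of lactone 10 | CC(C)(C)[Si](C)(C)OC1=C(OCOC)[C@@H]2OC(C)(C)O[C@@H]2[C@H](/C=C/OCc2ccc(OC)cc2)O1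
F2 | step 7 | tert-butyldimethylsilyl ester of acid 13 | CC(C)(C)[Si](C)(C)OC(=O)[C@@]1(OCOC)[C@@H]2OC(C)(C)O[C@@H]2C=C[C@H]1OCc1ccc(OC)cc1
F3 | step 4 | [(4-methoxybenzyloxy)methyl]diphenylphosphine oxide | COc1ccc(COCP(=O)(c2ccccc2)c2ccccc2)cc1
F4 | step 4 | threo β-hydroxy phosphine oxide adduct of 6 (one of the two threo diastereomers) | OC(=O)[C@@H](O)[C@@H]1OC(C)(C)O[C@@H]1[C@@H](O)[C@@H](O)[C@@H](OCc1ccc(OC)cc1)P(=O)(c1ccccc1)c1ccccc1
F5 | step 13 | cyclic 2,3-orthobenzoate (2,3-O-(α-methoxybenzylidene) derivative) of 20, either configuration at the orthoester carbon | O=C(OC[C@@]1(O)[C@@H]2OC(OC)(c3ccccc3)O[C@@H]2C=C[C@H]1OC(=O)c1ccccc1)c1ccccc1
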